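## The problem

Euchrenone b1 (20) is 5,7-dihydroxy-3-(4-hydroxy-3-prenylphenyl)-6,8-diprenylchromen-4-one (prenyl = 3-methylbut-2-en-1-yl), an isoflavone in which the benzopyranone (rings A and C) is joined to ring B through the C3–C1' bond. Ring A is a hexasubstituted benzene of the phloroglucinol type: C5, C7 and C8a carry oxygen, C6 and C8 carry prenyl groups and C4a carries the C4 carbonyl. Two prenyl groups and one acyl group therefore have to be placed, each exactly once, on the three equivalent carbons of a symmetric triphenol. Ring B needs one prenyl group ortho to its phenol and nothing else. The target has no stereocenter, so centres that arise on the way only have to disappear again and none has to direct another. The fragile groups are the three trisubstituted alkenes, each next to a phenol: they exclude quinone and halogen oxidants, peracids and hydrogenation, and strong acid closes them onto the neighbouring hydroxyl to give 2,2-dimethylchromans. The C2=C3 double bond of ring C should therefore come from an elimination and not from a dehydrogenation, and the last deprotection has to be mild. The feature that opens the route is C2, a lone CH carbon at the acetal oxidation level bonded only to O1 and C3. The oxygen-bound methylene of a methoxymethyl (MOM) ether on the C8a oxygen is such a carbon, and a carbene centred on C3, flanked by the C4 ketone and ring B, can reach it through a six-membered transition state.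

## Retrosynthesis

**20 back to 18.** No skeletal bond is cut in the first step back. The C2=C3 double bond of 20 is traced to the 2-methoxychroman-4-one 18, which carries MOM ethers on O5, O7 and O4'. Acid should remove the C2 methoxy group across C2–C3 to give the chromone 19 and then cleave the three MOM ethers in the same flask. Against dehydrogenation of a 2-unsubstituted isoflavanone, this needs no oxidant. It asks only that the acid treatment be short enough to spare the prenyl groups.

**18 back to 17.** Ring C of 18 is opened at C2–C3. This gives the diazo ketone 17, in which C2 is the O–CH2–O carbon of an ortho MOM ether and C3 is the diazo carbon. The neighbouring cut at O1–C2 would need a free ortho phenol on ring A and an external one-carbon electrophile. The cut at C3–C1' would need the finished chromone before ring B arrives. The C2–C3 cut uses a carbon that the protecting group already supplies, needs no differentiation of the two ortho oxygens (their MOM groups are equivalent), and leaves a leaving group on C2. Precursor 17 is acyclic between the two arenes. The forward reaction must favour C–H insertion over attack at the ether oxygen and at the alkenes.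

**17 back to 16.** The C=N2 unit is removed to give the deoxybenzoin 16. Its methylene is activated by both the ketone and ring B, so a direct diazo transfer under amine base should be enough.

**16 back to 8 and 14.** The C4–C4a bond between the ketone and ring A is cut. The donor is the aryllithium 15, made from the arene 8 at its only ring C–H, which lies between two MOM ethers. The acceptor is the Weinreb amide 14. A Friedel–Crafts or Hoesch acylation of a free diprenylphloroglucinol would need strong acid next to three alkenes, so it is set aside. The lithiation route is regiochemically unambiguous and joins the two halves in one step. It asks that addition to the amide beat deprotonation of its benzylic CH2.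

**8 back to 1, 2 and 4.** The two aryl–prenyl bonds of 8 are cut one after the other, through the aryllithiums 7 and 5, back to the tris-MOM ether 3 of phloroglucinol (1). MOM chloride (2) and prenyl bromide (4) are the other inputs. Symmetry does the regiochemical work: every ring hydrogen of 3 and of the mono-prenyl arene 6 lies between two MOM ethers, so each lithiation can give one product only. Direct C-prenylation of 1 would give mixtures of mono-, di- and tri-alkylated and O-alkylated material.

**14 back to 9 and 13.** The aryl–prenyl bond of ring B is cut to the aryl iodide 12 and the prenylstannane 13. Iodide 12 goes back through the iodophenol 11 and the phenol amide 10 to 4-hydroxyphenylacetic acid (9). A lithiation route is closed here by the acidic CH2 next to the amide, and direct C-prenylation of the phenol is unselective. Ortho iodination of a para-blocked phenol followed by cross-coupling fixes the position.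

## Roads not taken

**Alternative 1:** The cut goes through ring B at C1'–C6' and C2'=C3', so that ring B is built on a finished, MOM-protected 6,8-diprenylchromone. Forward, the chromon-3-ylacetaldehyde A2 and the vinyl ketone A3 would undergo amine-catalysed Michael addition and intramolecular aldol condensation (a Robinson-type annulation) to give the 2-prenylcyclohexenone A1. A1 must then be dehydrogenated to the ring B phenol.
- Merits: the ring B prenyl group sits next to the future phenol by construction. No phenol has to be functionalised ortho and no tin reagent is needed. In this respect it is cleaner than steps 5 to 7 of the chosen plan.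
- Weak points: the aromatisation is an oxidation of a molecule with three prenyl alkenes, which is the kind of step this target forbids. A2 already contains rings A and C with both prenyl groups and one more carbon on C3, so making it is no shorter than the chosen route to 16. A3 is not a catalogue compound. The stereocenter of A1 serves no purpose.
- Comparison: the chosen plan spends three ordinary steps on the ring B prenyl group and uses no oxidant at any stage.

**Alternative 2:** Ring A itself is cut. Four of its carbons (C6, C7, C8, C8a) would come from the cyclobutenone A5 and two (C4a, C5) from the siloxyalkyne A6. Heating should open A5 to a vinylketene, which adds to A6 in a [2+2] sense. The new cyclobutenone opens again and the dienylketene closes by 6π electrocyclisation, forming C8–C8a. The net result is insertion of the alkyne carbons between C8a and C6, giving the phenol A4.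
- Merits: the whole substitution pattern of ring A is written into two small fragments, so no regiochemical question arises. The three oxygens come out differentiated (free hydroxyl at C8a, silyl ether at C5, MOM ether at C7). The chosen plan cannot do this, and does not need to, because its ring A stays symmetric until the carbene takes one of two equivalent MOM groups.
- Weak points: A5 and A6 each need several steps. The prenyl alkenes must survive prolonged heating beside ketenes. A4 is still several operations from the target (desilylation, oxidation of the benzylic alcohol, introduction of C2, deprotection) and carries a stereocenter with no function.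
- Comparison: the ring construction is elegant but the fragments are long. The chosen plan reaches the same pattern from phloroglucinol in three steps by symmetry.

**Alternative 3:** Ring A is cut at C4a–C8a in a biomimetic way. The tetracarbonyl chain A8 would be folded by a magnesium alkoxide-mediated Claisen condensation of the C6 carbanion onto the C1 ester, giving the acylphloroglucinol A7.
- Merits: ring A arises with both prenyl groups and with free hydroxyls, so it needs no protecting groups and no organolithium chemistry. A7 is the classical isoflavone precursor, one one-carbon insertion and one deprotection from the target. That endgame is more proven than a carbene insertion, and here this road is at least as good as the last three steps of the chosen plan.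
- Weak points: A8 is hard to assemble. Two C-prenyl groups must be placed singly on defined carbons of a poly-β-carbonyl chain that is prone to O-alkylation and double alkylation. The folding has competitors: an aldol closure between C2 and C7, or lactonisation through an enol oxygen.
- Comparison: the chosen plan sets against it the certainty of the ring A pattern (symmetry plus directed metalation). It keeps the classical one-carbon insertion in reserve as a fallback for the key step.

Key step: step 10

Remark: prenyl means 3-methylbut-2-en-1-yl and MOM means methoxymethyl throughout. Compound 18 is expected as a racemic mixture of C2/C3 diastereomers and is carried on as such, since both centres become sp2 in step 11. The stannane 13 is taken as a purchased reagent.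

## Route

Step 1
Reactants: 1 phloroglucinol; 2 chloromethyl methyl ether
Product: 3 1,3,5-tris(methoxymethoxy)benzene
Conditions: NaH, 2, DMF, 0 °C to rt
Reagents that add atoms: chloromethyl methyl ether (2), COCCl
Why: Williamson-type O-alkylation of the three phenoxides (MOM ether formation); an excess of base and of 2 in DMF at low temperature should carry the reaction to the tris-ether and keep C-alkylation low.

Step 2
Reactants: 3 1,3,5-tris(methoxymethoxy)benzene; 4 1-bromo-3-methylbut-2-ene (prenyl bromide)
Product: 6 1,3,5-tris(methoxymethoxy)-2-(3-methylbut-2-en-1-yl)benzene, via [2,4,6-tris(methoxymethoxy)phenyl]lithium 5 (not isolated)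
Conditions: n-BuLi, THF, 0 °C; then 4, −78 °C to rt
Reagents that add atoms: 1-bromo-3-methylbut-2-ene (4), CC(C)=CCBr
Why: Directed ortho-metalation: a ring C–H between two MOM ethers is lithiated (all three positions are equivalent), and SN2 alkylation at the primary carbon of the allylic bromide should give the linear prenyl arene.

Step 3
Reactants: 6 1,3,5-tris(methoxymethoxy)-2-(3-methylbut-2-en-1-yl)benzene; 4 1-bromo-3-methylbut-2-ene
Product: 8 1,3,5-tris(methoxymethoxy)-2,4-bis(3-methylbut-2-en-1-yl)benzene, via [2,4,6-tris(methoxymethoxy)-3-(3-methylbut-2-en-1-yl)phenyl]lithium 7 (not isolated)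
Conditions: n-BuLi, THF, 0 °C; then 4, −78 °C to rt
Reagents that add atoms: 1-bromo-3-methylbut-2-ene (4), CC(C)=CCBr
Why: Second directed ortho-metalation and alkylation: the two remaining ring hydrogens of 6 are equivalent by symmetry and each lies between two MOM ethers, so ring lithiation can lead to one regioisomer only.

Step 4
Reactants: 9 4-hydroxyphenylacetic acid
Product: 10 2-(4-hydroxyphenyl)-N-methoxy-N-methylacetamide
Conditions: MeNHOMe·HCl, EDC·HCl, HOBt (cat.), N-methylmorpholine, CH2Cl2/DMF, 0 °C to rt
Reagents that add atoms: N,O-dimethylhydroxylamine hydrochloride, CNOC.Cl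
Why: Carbodiimide amide coupling (Weinreb amide formation); the amine outcompetes the phenol for the activated ester, so the phenol needs no protection.

Step 5
Reactants: 10 2-(4-hydroxyphenyl)-N-methoxy-N-methylacetamide
Product: 11 2-(4-hydroxy-3-iodophenyl)-N-methoxy-N-methylacetamide
Conditions: N-iodosuccinimide (1 equiv), TsOH·H2O (cat.), MeCN, 0 °C to rt
Reagents that add atoms: N-iodosuccinimide, O=C1CCC(=O)N1I
Why: Electrophilic aromatic iodination of a para-blocked phenol: the electrophile enters ortho to the hydroxyl, and one equivalent of reagent plus the deactivating effect of the first iodine should hold the reaction at mono-iodination.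

Step 6
Reactants: 11 2-(4-hydroxy-3-iodophenyl)-N-methoxy-N-methylacetamide; 2 chloromethyl methyl ether
Product: 12 2-[3-iodo-4-(methoxymethoxy)phenyl]-N-methoxy-N-methylacetamide
Conditions: 2, i-Pr2NEt, CH2Cl2, 0 °C to rt
Reagents that add atoms: chloromethyl methyl ether (2), COCCl
Why: MOM ether formation by O-alkylation of the phenol under amine base; the amide CH2 is not acidic enough to be touched.

Step 7
Reactants: 12 2-[3-iodo-4-(methoxymethoxy)phenyl]-N-methoxy-N-methylacetamide; 13 tributyl(3-methylbut-2-en-1-yl)stannane
Product: 14 N-methoxy-2-[4-(methoxymethoxy)-3-(3-methylbut-2-en-1-yl)phenyl]-N-methylacetamide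
Conditions: 13, Pd(PPh3)4 (cat.), DMF, 90 °C
Reagents that add atoms: tributyl(3-methylbut-2-en-1-yl)stannane (13), CCCC[Sn](CCCC)(CCCC)CC=C(C)C
Why: Stille cross-coupling: oxidative addition of zerovalent palladium to the aryl iodide, transfer of the allylic group from tin and reductive elimination at the less hindered primary terminus should give the linear prenyl arene; the Weinreb amide and the MOM ether are inert under these neutral conditions.

Step 8
Reactants: 8 1,3,5-tris(methoxymethoxy)-2,4-bis(3-methylbut-2-en-1-yl)benzene; 14 N-methoxy-2-[4-(methoxymethoxy)-3-(3-methylbut-2-en-1-yl)phenyl]-N-methylacetamide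
Product: 16 2-[4-(methoxymethoxy)-3-(3-methylbut-2-en-1-yl)phenyl]-1-[2,4,6-tris(methoxymethoxy)-3,5-bis(3-methylbut-2-en-1-yl)phenyl]ethan-1-one, via [2,4,6-tris(methoxymethoxy)-3,5-bis(3-methylbut-2-en-1-yl)phenyl]lithium 15 (not isolated)
Conditions: n-BuLi, THF, 0 °C to rt; then 14, −78 to 0 °C; aq. NH4Cl
Reagents that add atoms: none
Why: Directed ortho-metalation at the only ring C–H of 8, then acyl substitution on the Weinreb amide: the chelated tetrahedral adduct holds until work-up, so the ketone cannot be attacked twice, and low temperature is meant to favour addition over deprotonation of the benzylic CH2 of 14.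

Step 9
Reactants: 16 2-[4-(methoxymethoxy)-3-(3-methylbut-2-en-1-yl)phenyl]-1-[2,4,6-tris(methoxymethoxy)-3,5-bis(3-methylbut-2-en-1-yl)phenyl]ethan-1-one
Product: 17 2-diazo-2-[4-(methoxymethoxy)-3-(3-methylbut-2-en-1-yl)phenyl]-1-[2,4,6-tris(methoxymethoxy)-3,5-bis(3-methylbut-2-en-1-yl)phenyl]ethan-1-one
Conditions: 4-acetamidobenzenesulfonyl azide, DBU, MeCN, 0 °C to rt
Reagents that add atoms: 4-acetamidobenzenesulfonyl azide, CC(=O)Nc1ccc(cc1)S(=O)(=O)N=[N+]=[N-]
Why: Regitz diazo transfer: the CH2 of 16 is activated by the ketone and by ring B, so DBU should suffice for enolisation; the enolate attacks the terminal nitrogen of the sulfonyl azide and the adduct collapses to the diazo ketone and the sulfonamide, as is usual for aryl benzyl ketones without prior formylation.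

Step 10
Reactants: 17 2-diazo-2-[4-(methoxymethoxy)-3-(3-methylbut-2-en-1-yl)phenyl]-1-[2,4,6-tris(methoxymethoxy)-3,5-bis(3-methylbut-2-en-1-yl)phenyl]ethan-1-one
Product: 18 2-methoxy-5,7-bis(methoxymethoxy)-3-[4-(methoxymethoxy)-3-(3-methylbut-2-en-1-yl)phenyl]-6,8-bis(3-methylbut-2-en-1-yl)chroman-4-one (racemic, mixture of C2/C3 diastereomers)
Conditions: Rh2(OAc)4 (1–2 mol %), CH2Cl2, 40 °C, slow addition of 17 at high dilution
Reagents that add atoms: none
Why: Rh2(OAc)4 (divalent rhodium) should decompose 17 with loss of N2 to an aryl- and acyl-substituted (donor–acceptor) rhodium carbene at the future C3. The carbene should insert into one C–H bond of the O–CH2–O methylene of an ortho MOM ether in a concerted, asynchronous three-centre step with hydride-transfer character, forming C2–C3; the closest known reaction type is the intramolecular C–H insertion of rhodium carbenes from ortho-alkoxyaryl diazo ketones that gives chroman-4-ones. Ring C closes by 1,6-insertion through a six-membered transition state (C3, C4, C4a, C8a, O1, C2); the usual preference for five-membered rings has no outlet because the fifth atom from the carbene is the ether oxygen itself. The two ortho MOM groups are equivalent by the symmetry of ring A, so no regiochemical choice exists. C2 and C3 are new stereocenters set without control: the catalyst is achiral, so the product is racemic, the relative configuration follows from the insertion transition state, and C3 can epimerise next to the ketone. Both centres are erased in step 11, so any mixture serves. The step needs insertion to beat oxonium ylide formation at the aryl ether oxygen, cyclopropanation of the prenyl alkenes and carbene dimerisation. The substrate helps: the methylene is hydridic through two oxygens, the aryl ether oxygen is deactivated by conjugation with the acylated ring and crowded by a prenyl group, and the trisubstituted alkenes are out of reach, while slow addition suppresses dimerisation.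

Step 11
Reactants: 18 2-methoxy-5,7-bis(methoxymethoxy)-3-[4-(methoxymethoxy)-3-(3-methylbut-2-en-1-yl)phenyl]-6,8-bis(3-methylbut-2-en-1-yl)chroman-4-one
Product: 20 euchrenone b1, via tris(methoxymethyl) ether of euchrenone b1 19 (not isolated)
Conditions: HCl, MeOH, 40 °C, stopped at full conversion
Reagents that add atoms: none
Why: Acid-catalysed elimination of methanol from the 2-methoxy acetal (through the C4 enol or the C2 oxocarbenium ion) should give the chromone, and acetal exchange with methanol then removes the three MOM ethers as dimethoxymethane; C2 and C3 become sp2, so the stereocenters of 18 vanish.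

## Compound list

1 | phloroglucinol (benzene-1,3,5-triol) | Oc1cc(O)cc(O)c1 | starting material
2 | chloromethyl methyl ether | COCCl | starting material
3 | 1,3,5-tris(methoxymethoxy)benzene | COCOc1cc(OCOC)cc(OCOC)c1 | intermediate
4 | 1-bromo-3-methylbut-2-ene (prenyl bromide) | CC(C)=CCBr | starting material
5 | [2,4,6-tris(methoxymethoxy)phenyl]lithium | [Li]c1c(OCOC)cc(OCOC)cc1OCOC | intermediate (not isolated)
6 | 1,3,5-tris(methoxymethoxy)-2-(3-methylbut-2-en-1-yl)benzene | COCOc1cc(OCOC)c(CC=C(C)C)c(OCOC)c1 | intermediate
7 | [2,4,6-tris(methoxymethoxy)-3-(3-methylbut-2-en-1-yl)phenyl]lithium | [Li]c1c(OCOC)cc(OCOC)c(CC=C(C)C)c1OCOC | intermediate (not isolated)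
8 | 1,3,5-tris(methoxymethoxy)-2,4-bis(3-methylbut-2-en-1-yl)benzene | COCOc1cc(OCOC)c(CC=C(C)C)c(OCOC)c1CC=C(C)C | intermediate
9 | 4-hydroxyphenylacetic acid | OC(=O)Cc1ccc(O)cc1 | starting material
10 | 2-(4-hydroxyphenyl)-N-methoxy-N-methylacetamide | CON(C)C(=O)Cc1ccc(O)cc1 | intermediate
11 | 2-(4-hydroxy-3-iodophenyl)-N-methoxy-N-methylacetamide | CON(C)C(=O)Cc1ccc(O)c(I)c1 | intermediate
12 | 2-[3-iodo-4-(methoxymethoxy)phenyl]-N-methoxy-N-methylacetamide | CON(C)C(=O)Cc1ccc(OCOC)c(I)c1 | intermediate
13 | tributyl(3-methylbut-2-en-1-yl)stannane | CCCC[Sn](CCCC)(CCCC)CC=C(C)C | starting material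
14 | N-methoxy-2-[4-(methoxymethoxy)-3-(3-methylbut-2-en-1-yl)phenyl]-N-methylacetamide | CON(C)C(=O)Cc1ccc(OCOC)c(CC=C(C)C)c1 | intermediate
15 | [2,4,6-tris(methoxymethoxy)-3,5-bis(3-methylbut-2-en-1-yl)phenyl]lithium | [Li]c1c(OCOC)c(CC=C(C)C)c(OCOC)c(CC=C(C)C)c1OCOC | intermediate (not isolated)
16 | 2-[4-(methoxymethoxy)-3-(3-methylbut-2-en-1-yl)phenyl]-1-[2,4,6-tris(methoxymethoxy)-3,5-bis(3-methylbut-2-en-1-yl)phenyl]ethan-1-one | COCOc1c(CC=C(C)C)c(OCOC)c(CC=C(C)C)c(OCOC)c1C(=O)Cc1ccc(OCOC)c(CC=C(C)C)c1 | intermediate
17 | 2-diazo-2-[4-(methoxymethoxy)-3-(3-methylbut-2-en-1-yl)phenyl]-1-[2,4,6-tris(methoxymethoxy)-3,5-bis(3-methylbut-2-en-1-yl)phenyl]ethan-1-one | COCOc1c(CC=C(C)C)c(OCOC)c(CC=C(C)C)c(OCOC)c1C(=O)C(=[N+]=[N-])c1ccc(OCOC)c(CC=C(C)C)c1 | intermediate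
18 | 2-methoxy-5,7-bis(methoxymethoxy)-3-[4-(methoxymethoxy)-3-(3-methylbut-2-en-1-yl)phenyl]-6,8-bis(3-methylbut-2-en-1-yl)chroman-4-one (racemic, both C2/C3 diastereomers) | COCOc1c(CC=C(C)C)c(OCOC)c(CC=C(C)C)c2OC(OC)C(c3ccc(OCOC)c(CC=C(C)C)c3)C(=O)c12 | intermediate
19 | 5,7-bis(methoxymethoxy)-3-[4-(methoxymethoxy)-3-(3-methylbut-2-en-1-yl)phenyl]-6,8-bis(3-methylbut-2-en-1-yl)-4H-chromen-4-one | COCOc1ccc(-c2coc3c(CC=C(C)C)c(OCOC)c(CC=C(C)C)c(OCOC)c3c2=O)cc1CC=C(C)C | intermediate (not isolated)
20 | euchrenone b1, 5,7-dihydroxy-3-[4-hydroxy-3-(3-methylbut-2-en-1-yl)phenyl]-6,8-bis(3-methylbut-2-en-1-yl)-4H-chromen-4-one | CC(C)=CCc1cc(-c2coc3c(CC=C(C)C)c(O)c(CC=C(C)C)c(O)c3c2=O)ccc1O | target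

## Step count and risks

Total step count: 11. Longest linear sequence: 8 steps (steps 4 to 11, from 9); the ring A branch from 1 runs through 7 steps (1, 2, 3, 8, 9, 10, 11).

**Step 10 (key step).** The most likely failure is attack of the carbene on the aryl ether oxygen to give a five-membered oxonium ylide, followed by 1,2-migration of the methoxymethyl group, which migrates well. Carbene dimerisation at too high a concentration is the second risk. A less electrophilic carboxamidate catalyst such as dirhodium tetrakis(caprolactamate) is the first adjustment within the step. The fallback leaves the carbene and sets out from 16. Heating 16 with N,N-dimethylformamide dimethyl acetal in toluene should give the enaminone (E)-3-(dimethylamino)-2-[4-(methoxymethoxy)-3-(3-methylbut-2-en-1-yl)phenyl]-1-[2,4,6-tris(methoxymethoxy)-3,5-bis(3-methylbut-2-en-1-yl)phenyl]prop-2-en-1-one F1; its alkene geometry is immaterial. Treatment of F1 with HCl in methanol should cleave the MOM ethers, and the freed ortho phenol then adds to the enaminone and expels dimethylamine. This closes ring C by the classical deoxybenzoin route and comes back to the route at 20.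

**Step 8.** The hindered and strongly basic aryllithium 15 may deprotonate the benzylic CH2 of 14 instead of adding to the amide carbonyl, which would return both partners. The fallback sets out from 14 and replaces acyl substitution by addition and oxidation. Reduction of 14 with i-Bu2AlH at −78 °C should give 2-[4-(methoxymethoxy)-3-(3-methylbut-2-en-1-yl)phenyl]acetaldehyde F2. Transmetalation of 15 with CeCl3 gives the much less basic dichloro[2,4,6-tris(methoxymethoxy)-3,5-bis(3-methylbut-2-en-1-yl)phenyl]cerium F3. F3 should add to F2 to give racemic 2-[4-(methoxymethoxy)-3-(3-methylbut-2-en-1-yl)phenyl]-1-[2,4,6-tris(methoxymethoxy)-3,5-bis(3-methylbut-2-en-1-yl)phenyl]ethan-1-ol F4. Oxidation of F4 with Dess–Martin periodinane comes back to the route at 16.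

**Step 11.** During the time needed to cleave three MOM ethers, acid may cyclise a prenyl group onto a freed ortho phenol (chroman formation) or add HCl or methanol across an alkene. The fallback sets out from 18 and separates the two events. Catalytic pyridinium p-toluenesulfonate in warm toluene should eliminate methanol only, and 19 is then isolated. The MOM ethers of 19 are cleaved by ZnBr2 and propane-1-thiol in CH2Cl2 at 0 °C, a fast Lewis acid method with a thiol scavenger and no protic acid. This comes back at 20 and makes no compound outside the compound list (F0).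

**Step 7.** Allylic transposition during transfer from tin or reductive elimination would give the 1,1-dimethylallyl isomer, and protodeiodination would waste 12. The fallback sets out from 10 and builds the prenyl group in two stages.
- O-Allylation with allyl bromide and K2CO3 gives N-methoxy-N-methyl-2-[4-(prop-2-en-1-yloxy)phenyl]acetamide F5.
- Thermal Claisen rearrangement gives 2-[4-hydroxy-3-(prop-2-en-1-yl)phenyl]-N-methoxy-N-methylacetamide F6.
- Protection with 2 and i-Pr2NEt gives N-methoxy-2-[4-(methoxymethoxy)-3-(prop-2-en-1-yl)phenyl]-N-methylacetamide F7.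
- Cross-metathesis of F7 with excess 2-methylbut-2-ene and the second-generation Grubbs catalyst comes back to the route at 14.

**Step 3.** The doubly activated benzylic and allylic CH2 of the prenyl group in 6 may be deprotonated in competition with the ring C–H. This would lead to side-chain alkylation or alkene migration. The same concern applies, to a lesser degree, to the lithiation in step 8. The fallback sets out from 3 and replaces deprotonation by halogen–lithium exchange, which at −78 °C is faster than any deprotonation.
- Two equivalents of N-bromosuccinimide should give 2,4-dibromo-1,3,5-tris(methoxymethoxy)benzene F8, before any alkene is present.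
- One equivalent of n-BuLi at −78 °C gives [3-bromo-2,4,6-tris(methoxymethoxy)phenyl]lithium F9.
- Alkylation of F9 with 4 gives 2-bromo-1,3,5-tris(methoxymethoxy)-4-(3-methylbut-2-en-1-yl)benzene F10.
- A second exchange on F10 gives 7, and 4 then comes back to the route at 8.

## Further compounds

F1 | step 10 | (E)-3-(dimethylamino)-2-[4-(methoxymethoxy)-3-(3-methylbut-2-en-1-yl)phenyl]-1-[2,4,6-tris(methoxymethoxy)-3,5-bis(3-methylbut-2-en-1-yl)phenyl]prop-2-en-1-one | CN(C)/C=C(/C(=O)c1c(OCOC)c(CC=C(C)C)c(OCOC)c(CC=C(C)C)c1OCOC)c1ccc(OCOC)c(CC=C(C)C)c1
F2 | step 8 | 2-[4-(methoxymethoxy)-3-(3-methylbut-2-en-1-yl)phenyl]acetaldehyde | O=CCc1ccc(OCOC)c(CC=C(C)C)c1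
F3 | step 8 | dichloro[2,4,6-tris(methoxymethoxy)-3,5-bis(3-methylbut-2-en-1-yl)phenyl]cerium | Cl[Ce](Cl)c1c(OCOC)c(CC=C(C)C)c(OCOC)c(CC=C(C)C)c1OCOC
F4 | step 8 | (racemic) 2-[4-(methoxymethoxy)-3-(3-methylbut-2-en-1-yl)phenyl]-1-[2,4,6-tris(methoxymethoxy)-3,5-bis(3-methylbut-2-en-1-yl)phenyl]ethan-1-ol | COCOc1c(CC=C(C)C)c(OCOC)c(CC=C(C)C)c(OCOC)c1C(O)Cc1ccc(OCOC)c(CC=C(C)C)c1
F0 | step 11 | none | none
F5 | step 7 | N-methoxy-N-methyl-2-[4-(prop-2-en-1-yloxy)phenyl]acetamide | CON(C)C(=O)Cc1ccc(OCC=C)cc1
F6 | step 7 | 2-[4-hydroxy-3-(prop-2-en-1-yl)phenyl]-N-methoxy-N-methylacetamide | CON(C)C(=O)Cc1ccc(O)c(CC=C)c1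
F7 | step 7 | N-methoxy-2-[4-(methoxymethoxy)-3-(prop-2-en-1-yl)phenyl]-N-methylacetamide | CON(C)C(=O)Cc1ccc(OCOC)c(CC=C)c1
F8 | step 3 | 2,4-dibromo-1,3,5-tris(methoxymethoxy)benzene | COCOc1cc(OCOC)c(Br)c(OCOC)c1Br
F9 | step 3 | [3-bromo-2,4,6-tris(methoxymethoxy)phenyl]lithium | [Li]c1c(OCOC)cc(OCOC)c(Br)c1OCOC
F10 | step 3 | 2-bromo-1,3,5-tris(methoxymethoxy)-4-(3-methylbut-2-en-1-yl)benzene | COCOc1cc(OCOC)c(CC=C(C)C)c(OCOC)c1Br
A1 | alternative 1 | (racemic) 5,7-bis(methoxymethoxy)-6,8-bis(3-methylbut-2-en-1-yl)-3-[3-(3-methylbut-2-en-1-yl)-4-oxocyclohex-2-en-1-yl]-4H-chromen-4-one | O=C1CCC(c2coc3c(CC=C(C)C)c(OCOC)c(CC=C(C)C)c(OCOC)c3c2=O)C=C1CC=C(C)C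
A2 | alternative 1 | 2-[5,7-bis(methoxymethoxy)-6,8-bis(3-methylbut-2-en-1-yl)-4-oxo-4H-chromen-3-yl]acetaldehyde | O=CCc1coc2c(CC=C(C)C)c(OCOC)c(CC=C(C)C)c(OCOC)c2c1=O
A3 | alternative 1 | 7-methylocta-1,6-dien-3-one | C=CC(=O)CCC=C(C)C
A4 | alternative 2 | (racemic) 2-[1-(tert-butyldimethylsilyloxy)-2-[4-(methoxymethoxy)-3-(3-methylbut-2-en-1-yl)phenyl]ethyl]-5-(methoxymethoxy)-4,6-bis(3-methylbut-2-en-1-yl)-3-(triisopropylsilyloxy)phenol | Oc1c(CC=C(C)C)c(OCOC)c(CC=C(C)C)c(O[Si](C(C)C)(C(C)C)C(C)C)c1C(O[Si](C)(C)C(C)(C)C)Cc1ccc(OCOC)c(CC=C(C)C)c1
A5 | alternative 2 | (racemic) 3-(methoxymethoxy)-2,4-bis(3-methylbut-2-en-1-yl)cyclobut-2-en-1-one | O=C1C(CC=C(C)C)=C(OCOC)C1CC=C(C)C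
A6 | alternative 2 | (racemic) tert-butyldimethyl{[1-[4-(methoxymethoxy)-3-(3-methylbut-2-en-1-yl)phenyl]-4-(triisopropylsilyloxy)but-3-yn-2-yl]oxy}silane | CC(C)[Si](OC#CC(Cc1ccc(OCOC)c(CC=C(C)C)c1)O[Si](C)(C)C(C)(C)C)(C(C)C)C(C)C
A7 | alternative 3 | 2-[4-(methoxymethoxy)-3-(3-methylbut-2-en-1-yl)phenyl]-1-[2,4,6-trihydroxy-3,5-bis(3-methylbut-2-en-1-yl)phenyl]ethan-1-one | O=C(Cc1ccc(OCOC)c(CC=C(C)C)c1)c1c(O)c(CC=C(C)C)c(O)c(CC=C(C)C)c1O
A8 | alternative 3 | methyl 8-[4-(methoxymethoxy)-3-(3-methylbut-2-en-1-yl)phenyl]-2,4-bis(3-methylbut-2-en-1-yl)-3,5,7-trioxooctanoate (mixture of stereoisomers and tautomers) | COC(=O)C(CC=C(C)C)C(=O)C(CC=C(C)C)C(=O)CC(=O)Cc1ccc(OCOC)c(CC=C(C)C)c1
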